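**Assumptions (one line each)**
- The target has a single stereocentre, the quaternary ring carbon, which is (R) by CIP (C=O > ring C(Me)=C > CH2-farnesyl > CH3). I assume this is the natural configuration.
- I assume the UbiA-type aromatic prenyltransferase can be obtained by heterologous expression as a microsomal preparation. It is not a catalogue item.

**Retrosynthesis**
1. The target is 5-farnesyl-3,5-dimethylorsellinic acid, with the farnesyl group on the ring carbon (DMOA C-5) that already bears a methyl group. The disconnection is enzymatic dearomative ipso-C-farnesylation of 3,5-dimethylorsellinic acid (DMOA, 5) with farnesyl diphosphate (FPP, 6).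
2. DMOA comes from its methyl ester (4) by SN2 ester cleavage.
3. Ester 4 comes from the commercial resorcylate atraric acid (1) by installing the missing C-5 methyl group as CHO followed by CH3.
4. No ring is constructed. The aromatic ring is commercial, and the quaternary stereocentre is created only in the last step.

**Route**

**Step 1**
- Reactants: 1 (methyl 2,4-dihydroxy-3,6-dimethylbenzoate, atraric acid); 2 (N,N-dimethylformamide)
- Product: 3 (methyl 5-formyl-2,4-dihydroxy-3,6-dimethylbenzoate)
- Conditions: POCl3, DMF, 0 °C to 50 °C; then aq. NaOAc, rt
- Reagents that add atoms: DMF, CN(C)C=O (supplies the CHO group). POCl3 only activates DMF and is not incorporated.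
- Why: Vilsmeier–Haack formylation goes at C-5, the only free ring C–H, which is ortho to 4-OH and para to 2-OH. No stereocentre is formed.

**Step 2**
- Reactants: 3
- Product: 4 (methyl 2,4-dihydroxy-3,5,6-trimethylbenzoate, methyl DMOA ester)
- Conditions: Et3SiH (4 equiv), TFA, CH2Cl2, 0 °C to rt
- Reagents that add atoms: none
- Why: Ionic hydrogenation (silane/TFA deoxygenation) proceeds through a benzylic cation stabilised by the ortho and para OH groups, converting ArCHO to ArCH3. The methyl ester and phenols are untouched, and no alkenes are present yet.

**Step 3**
- Reactants: 4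
- Product: 5 (3,5-dimethylorsellinic acid, DMOA)
- Conditions: LiI, pyridine, reflux (115 °C), 3 h; then cold 1 M HCl to pH 3 and EtOAc extraction
- Reagents that add atoms: none (iodide leaves as MeI)
- Why: SN2 dealkylation of the methyl ester gives the carboxylate directly. The hindered, chelated ester resists hydrolysis, and the carboxylate avoids protodecarboxylation until the mild acidification.

**Step 4**
- Reactants: 5; 6 ((2E,6E)-farnesyl diphosphate)
- Product: 7 (target, (3R)-farnesyl-DMOA)
- Conditions: FPP, prenyltransferase microsomes (the enzyme from a screening panel that gives (3R)-7), 50 mM Tris-HCl pH 7.5, 5 mM MgCl2, 30 °C, 3–12 h; then acidify to pH 3, extract with EtOAc, RP-HPLC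
- Reagents that add atoms: FPP, CC(C)=CCC/C(C)=C/CC/C(C)=C/COP(=O)(O)OP(=O)(O)O (the farnesyl C15H25 group is transferred; PPi is lost)
- Why: The UbiA-type prenyltransferase ionises FPP and the DMOA phenolate attacks through C-5, which is ortho to 4-O⁻ and para to 2-OH. This gives a dearomative ipso-alkylation (a Friedel–Crafts-type prenylation) to the 2,4-dienone tautomer. The active site of the chosen enzyme selects C-5 over C-3 and one prochiral face, so the new quaternary centre is (R). The E,E-alkene geometry is retained because the reaction is an SN2-like allylic transfer at C-1 of FPP. The acid is not subsequently manipulated, so the stereocentre is not scrambled. It has no α-H, so it cannot epimerise.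

**Compound list**

| No. | Name | SMILES | Role |
|---|---|---|---|
| 1 | Methyl 2,4-dihydroxy-3,6-dimethylbenzoate (atraric acid) | COC(=O)c1c(C)cc(O)c(C)c1O | starting material |
| 2 | N,N-Dimethylformamide | CN(C)C=O | starting material (formyl source) |
| 3 | Methyl 5-formyl-2,4-dihydroxy-3,6-dimethylbenzoate | COC(=O)c1c(C)c(C=O)c(O)c(C)c1O | intermediate |
| 4 | Methyl 2,4-dihydroxy-3,5,6-trimethylbenzoate | COC(=O)c1c(C)c(C)c(O)c(C)c1O | intermediate |
| 5 | 3,5-Dimethylorsellinic acid (2,4-dihydroxy-3,5,6-trimethylbenzoic acid) | OC(=O)c1c(C)c(C)c(O)c(C)c1O | intermediate |
| 6 | (2E,6E)-Farnesyl diphosphate | CC(C)=CCC/C(C)=C/CC/C(C)=C/COP(=O)(O)OP(=O)(O)O | starting material |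
| 7 | (3R)-6-Hydroxy-2,3,5-trimethyl-4-oxo-3-[(2E,6E)-3,7,11-trimethyldodeca-2,6,10-trien-1-yl]cyclohexa-1,5-diene-1-carboxylic acid (farnesyl-DMOA) | CC(C)=CCC/C(C)=C/CC/C(C)=C/C[C@@]1(C)C(=O)C(C)=C(O)C(C(=O)O)=C1C | target |

**Totals**
- Total step count: 4
- Longest linear sequence: 4 steps from 1

**Three steps most likely to fail, with fallbacks**

1. **Step 4, enzymatic ipso-farnesylation.** The enzyme is membrane-bound, expression is poor, and yields may be low.
   - Fallback: chemical dearomative alkylation of ester 4 with farnesyl bromide (base, chiral phase-transfer catalyst) to give the methyl ester of the target, or the racemate resolved by preparative chiral HPLC. Then cleave the ester with LiI as in step 3. Regioselectivity between C-5 and C-3 would need to be checked.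

2. **Step 3, LiI ester cleavage.** The hindered ester may cleave slowly, and DMOA may protodecarboxylate on heating or acidification.
   - Fallback: skip steps 1–3 and obtain DMOA biosynthetically. Express the DMOA polyketide synthase (AusA/Trt4 type) in yeast or Aspergillus from acetyl-CoA, malonyl-CoA and SAM, then feed the isolated DMOA into step 4.

3. **Steps 1–2, C-5 formylation and deoxygenation.** C-5 is flanked by OH and CH3, so Vilsmeier formylation may be slow, and the hydroxybenzaldehyde may stall at the benzyl alcohol.
   - Fallback: replace the sequence with a Mannich aminomethylation at C-5 (Me2NH, CH2O), then N-methylation with MeI and hydrogenolysis (H2, Pd/C) of the benzylammonium salt to ArCH3.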